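**Plan**

- Retrosynthesis: the acid is freed last from a benzyl ester and the side-chain C2' ketone comes from a silyl-protected carbinol. The arene is the dehydrogenation product of a 2,4-dioxocyclohexane-1-carboxylate, which is cut at C2–C3 (Claisen), then C1–C6 (Michael), then C5=C6 (cross-metathesis), and the chain at C1'–C2' (allylation of dodecanal).
- Enabling feature: on the benzene ring (C1 carboxyl, C2 OH, C3 H, C4 OMe, C6 side chain) the C1-carboxyl/C2-oxygen pair is a masked malonate and the C3/C4-oxygen pair a masked methyl ketone, so C2–C3 is a Claisen bond. In the non-aromatic ring the C4 oxygen lies remote from the ester and is the one etherified.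
- Forward: allylation, silylation and metathesis build the chain; malonate conjugate addition and Claisen closure give the only ring; C4 O-methylation and DDQ make the arene; desilylation, oxidation and hydrogenolysis finish.
- Stereochemistry: the target is achiral. The carbinol centre is made racemic and ends as a ketone; the sp3 ring centres are diastereomer mixtures erased on aromatisation.

Key step: step 5

Assumption: because the target has no stereocentre, the racemic carbinol and all diastereomer mixtures are carried forward without separation. Benzyl esters replace methyl esters so the acid can be released without hydroxide, and a tert-butyldiphenylsilyl ether is used because it must survive acidic methanol in step 6.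

**Route**

Step 1
Reactants: 1 dodecanal; 2 allylmagnesium bromide
Product: 3 rac-pentadec-1-en-4-ol
Conditions: CH2=CHCH2MgBr (1.2 equiv), Et2O, -78 to 0 °C; then 1 M HCl
Reagents that add atoms: none
Why: Grignard 1,2-addition of the allyl nucleophile to an unhindered aliphatic aldehyde forms the C1'–C2' bond, and the racemic carbinol suffices because this centre ends as a ketone.

Step 2
Reactants: 3 rac-pentadec-1-en-4-ol
Product: 4 tert-butyl(pentadec-1-en-4-yloxy)diphenylsilane (racemic)
Conditions: TBDPSCl, imidazole, DMAP (cat.), DMF, rt
Reagents that add atoms: tert-butyl(chloro)diphenylsilane, CC(C)(C)[Si](Cl)(c1ccccc1)c1ccccc1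
Why: Imidazole-promoted silylation of a secondary alcohol; this silyl ether is chosen because it should withstand the alkoxide of step 5, the acidic methanol of step 6 and DDQ in step 7.

Step 3
Reactants: 4 tert-butyl(pentadec-1-en-4-yloxy)diphenylsilane; 5 methyl vinyl ketone
Product: 6 (3E)-6-(tert-butyldiphenylsilyloxy)heptadec-3-en-2-one (racemic)
Conditions: 5 (3 equiv), second-generation Grubbs catalyst RuCl2(=CHPh)(H2IMes)(PCy3) (5 mol %), CH2Cl2, 40 °C
Reagents that add atoms: none
Why: Olefin cross-metathesis of a terminal alkene with an electron-poor enone is selective for the cross product and should give the E enone under thermodynamic control, the silyl ether being remote from the reacting alkene.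

Step 4
Reactants: 6 (3E)-6-(tert-butyldiphenylsilyloxy)heptadec-3-en-2-one; 7 dibenzyl malonate
Product: 8 dibenzyl 2-[6-(tert-butyldiphenylsilyloxy)-2-oxoheptadecan-4-yl]propanedioate (diastereomer mixture)
Conditions: 7 (1.2 equiv), KOtBu (10 mol %), THF, 0 °C to rt; AcOH quench
Reagents that add atoms: none
Why: Base-catalysed Michael addition of the malonate anion to the enone β-carbon forms the future C1–C6 bond; with only catalytic base, proton transfer to the adduct enolate should outrun both gamma-deprotonation of the enone (which could expel the silyloxy group) and ring closure, so the open adduct can be isolated.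

Step 5
Reactants: 8 dibenzyl 2-[6-(tert-butyldiphenylsilyloxy)-2-oxoheptadecan-4-yl]propanedioate
Product: 9 benzyl 6-[2-(tert-butyldiphenylsilyloxy)tridecyl]-2,4-dioxocyclohexane-1-carboxylate (enolised; diastereomer mixture)
Conditions: KOtBu (2.2 equiv), t-BuOH/THF (1:1), 0 to 45 °C; then cold 1 M HCl to pH 3
Reagents that add atoms: none
Why: Excess tert-butoxide deprotonates the malonate and, reversibly, the terminal methyl of the ketone; the methyl enolate (future C3) adds to one benzyl ester carbonyl (future C2) and the tetrahedral intermediate expels benzyloxide, so the C2–C3 bond and the six-membered ring form in one intramolecular Claisen (Dieckmann-type) condensation. The closest known reaction is the alkoxide-mediated Michael–Claisen sequence from enones and malonates to 6-alkyl-2,4-dioxocyclohexanecarboxylates, the standard entry to dihydro-orsellinates and olivetol precursors. The ring closes in a 6-(enolexo)-exo-trig mode. C1 becomes a stereocentre but is freely epimerisable and, like C6, is erased in step 7, so no stereocontrol is needed. The selectivity required is the site of enolisation: the internal methylene enolate could only close a four-membered ring or revert by retro-Michael cleavage, whereas the methyl enolate reaches the ester through a six-membered transition state, and the two benzyl esters are constitutionally equivalent acceptors. Deprotonation of the product, a vinylogous acid, to its potassium salt should drain these equilibria towards the ring.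

Step 6
Reactants: 9 benzyl 6-[2-(tert-butyldiphenylsilyloxy)tridecyl]-2,4-dioxocyclohexane-1-carboxylate
Product: 10 benzyl 6-[2-(tert-butyldiphenylsilyloxy)tridecyl]-4-methoxy-2-oxocyclohex-3-ene-1-carboxylate (diastereomer mixture)
Conditions: HC(OMe)3 (1.5 equiv), camphorsulfonic acid (5 mol %), MeOH, rt
Reagents that add atoms: trimethyl orthoformate, COC(OC)OC; methanol, CO
Why: Acid-catalysed enol ether formation of a cyclic 1,3-dione (vinylogous esterification) is reversible; methanol adds at the less hindered C4 carbonyl, and the 4-methoxy-2-oxo isomer should be the thermodynamic product because its C2 carbonyl stays paired with the C1 ester as a hydrogen-bonded β-keto ester, while the silyl ether and benzyl ester tolerate catalytic acid at rt.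

Step 7
Reactants: 10 benzyl 6-[2-(tert-butyldiphenylsilyloxy)tridecyl]-4-methoxy-2-oxocyclohex-3-ene-1-carboxylate
Product: 11 benzyl 6-[2-(tert-butyldiphenylsilyloxy)tridecyl]-2-hydroxy-4-methoxybenzoate (racemic)
Conditions: DDQ (1.2 equiv), toluene, rt to 80 °C
Reagents that add atoms: none
Why: DDQ dehydrogenation of a cyclohexenone to a phenol: hydride transfer from C6 of the β-keto ester dienol gives a cation stabilised by both ring oxygens, and loss of the C5 proton gives the arene with C2 as the ester-chelated phenol and C4 as the methyl ether.

Step 8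
Reactants: 11 benzyl 6-[2-(tert-butyldiphenylsilyloxy)tridecyl]-2-hydroxy-4-methoxybenzoate
Product: 12 benzyl 2-hydroxy-6-(2-hydroxytridecyl)-4-methoxybenzoate (racemic)
Conditions: Bu4NF (3 equiv), AcOH (3 equiv), THF, rt to 40 °C
Reagents that add atoms: none
Why: Fluoride cleavage of the silyl ether is driven by Si–F bond formation; acetic acid buffering keeps the freed secondary alcohol protonated so it should not attack the neighbouring benzyl ester, itself a poor acyl donor (2,6-disubstituted and conjugated with two oxygen donors).

Step 9
Reactants: 12 benzyl 2-hydroxy-6-(2-hydroxytridecyl)-4-methoxybenzoate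
Product: 13 benzyl 2-hydroxy-4-methoxy-6-(2-oxotridecyl)benzoate
Conditions: Dess–Martin periodinane (1.3 equiv), CH2Cl2, 0 °C to rt
Reagents that add atoms: none
Why: Dess–Martin oxidation converts the secondary alcohol to the ketone under near-neutral conditions that the chelated salicylate phenol and the benzyl ester should tolerate, and it removes both the last stereocentre and the nucleophile that could lactonise.

Step 10
Reactants: 13 benzyl 2-hydroxy-4-methoxy-6-(2-oxotridecyl)benzoate
Product: 14 2-hydroxy-4-methoxy-6-(2-oxotridecyl)benzoic acid (target)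
Conditions: H2 (1 atm), 10 % Pd/C, EtOAc, rt; filtration and evaporation without acid or heat
Reagents that add atoms: none
Why: Hydrogenolysis of the benzyl ester over palladium on carbon frees the acid under neutral conditions, avoiding hydroxide on a hindered salicylate that carries an enolisable 2-oxoalkyl group; the aliphatic ketone, aryl methyl ether and arene are inert at 1 atm.

**Compound list**

1 | dodecanal | CCCCCCCCCCCC=O | starting material
2 | allylmagnesium bromide | C=CC[Mg]Br | starting material
3 | rac-pentadec-1-en-4-ol | CCCCCCCCCCCC(O)CC=C | intermediate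
4 | tert-butyl(pentadec-1-en-4-yloxy)diphenylsilane (racemic) | CCCCCCCCCCCC(O[Si](c1ccccc1)(c1ccccc1)C(C)(C)C)CC=C | intermediate
5 | methyl vinyl ketone (but-3-en-2-one) | CC(=O)C=C | starting material
6 | (3E)-6-(tert-butyldiphenylsilyloxy)heptadec-3-en-2-one (racemic) | CCCCCCCCCCCC(O[Si](c1ccccc1)(c1ccccc1)C(C)(C)C)C/C=C/C(C)=O | intermediate
7 | dibenzyl malonate | O=C(CC(=O)OCc1ccccc1)OCc1ccccc1 | starting material
8 | dibenzyl 2-[6-(tert-butyldiphenylsilyloxy)-2-oxoheptadecan-4-yl]propanedioate (diastereomer mixture) | CCCCCCCCCCCC(O[Si](c1ccccc1)(c1ccccc1)C(C)(C)C)CC(CC(C)=O)C(C(=O)OCc1ccccc1)C(=O)OCc1ccccc1 | intermediate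
9 | benzyl 6-[2-(tert-butyldiphenylsilyloxy)tridecyl]-2,4-dioxocyclohexane-1-carboxylate (enolised; diastereomer mixture) | CCCCCCCCCCCC(O[Si](c1ccccc1)(c1ccccc1)C(C)(C)C)CC1CC(=O)CC(=O)C1C(=O)OCc1ccccc1 | intermediate
10 | benzyl 6-[2-(tert-butyldiphenylsilyloxy)tridecyl]-4-methoxy-2-oxocyclohex-3-ene-1-carboxylate (diastereomer mixture) | CCCCCCCCCCCC(O[Si](c1ccccc1)(c1ccccc1)C(C)(C)C)CC1CC(OC)=CC(=O)C1C(=O)OCc1ccccc1 | intermediate
11 | benzyl 6-[2-(tert-butyldiphenylsilyloxy)tridecyl]-2-hydroxy-4-methoxybenzoate (racemic) | CCCCCCCCCCCC(O[Si](c1ccccc1)(c1ccccc1)C(C)(C)C)Cc1cc(OC)cc(O)c1C(=O)OCc1ccccc1 | intermediate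
12 | benzyl 2-hydroxy-6-(2-hydroxytridecyl)-4-methoxybenzoate (racemic) | CCCCCCCCCCCC(O)Cc1cc(OC)cc(O)c1C(=O)OCc1ccccc1 | intermediate
13 | benzyl 2-hydroxy-4-methoxy-6-(2-oxotridecyl)benzoate | CCCCCCCCCCCC(=O)Cc1cc(OC)cc(O)c1C(=O)OCc1ccccc1 | intermediate
14 | 2-hydroxy-4-methoxy-6-(2-oxotridecyl)benzoic acid | CCCCCCCCCCCC(=O)Cc1cc(OC)cc(O)c1C(=O)O | target

**Summary**

Total step count: 10. Longest linear sequence: 10 steps, from dodecanal.

Steps most likely to fail:

1. Step 6. Methylation may go to the wrong enol oxygen, continue to a bis(enol ether) of the β-keto ester, or the silyl group may be lost slowly in acidic methanol. Fallback, setting out from 9: the two oxygens are told apart on the arene instead. Bromine (1.0 equiv) in DMF at 0 °C should brominate the dione to benzyl 3-bromo-6-[2-(tert-butyldiphenylsilyloxy)tridecyl]-2,4-dioxocyclohexane-1-carboxylate F1 (not isolated), which on warming loses hydrogen bromide and tautomerises to benzyl 6-[2-(tert-butyldiphenylsilyloxy)tridecyl]-2,4-dihydroxybenzoate F2. Iodomethane (1.1 equiv) with K2CO3 in acetone should then methylate only the C4 hydroxyl, the C2 hydroxyl being locked in a hydrogen bond to the ester. The sequence returns to the route at 11.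

2. Step 8. The freed alkoxide may lactonise onto the ortho ester, expelling benzyl alcohol and giving a 3,4-dihydroisocoumarin. Fallback, setting out from 11: the ester is removed before the silyl ether, so no acyl donor is present when the alcohol appears. Hydrogenolysis (H2, Pd/C, EtOAc) should give 6-[2-(tert-butyldiphenylsilyloxy)tridecyl]-2-hydroxy-4-methoxybenzoic acid F3. Bu4NF in THF should then give 2-hydroxy-6-(2-hydroxytridecyl)-4-methoxybenzoic acid F4, kept as its tetrabutylammonium carboxylate and not acidified. Dess–Martin oxidation of that salt gives the ketone, and the sequence returns to the route at 14.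

3. Step 5. Retro-Michael cleavage, followed by loss of the silyloxy group from the regenerated enone, may outrun ring closure, and closure may be slow because the malonate sits as its unreactive enolate. Fallback, setting out from 4: the same dione is assembled with the opposite Michael–Claisen polarity. Cross-metathesis of 4 with methyl acrylate (same ruthenium catalyst) should give methyl (2E)-5-(tert-butyldiphenylsilyloxy)hexadec-2-enoate F5. Benzyl acetoacetate and KOtBu in t-BuOH should add to it to give 1-benzyl 5-methyl 2-acetyl-3-[2-(tert-butyldiphenylsilyloxy)tridecyl]pentanedioate F6 (not isolated). The acetyl methyl enolate of F6 then closes onto the methyl ester, forming C3–C4 in place of C2–C3 with loss of methanol. The sequence returns to the route at 9.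

**Further compounds**

F1 | step 6 | benzyl 3-bromo-6-[2-(tert-butyldiphenylsilyloxy)tridecyl]-2,4-dioxocyclohexane-1-carboxylate | CCCCCCCCCCCC(O[Si](c1ccccc1)(c1ccccc1)C(C)(C)C)CC1CC(=O)C(Br)C(=O)C1C(=O)OCc1ccccc1
F2 | step 6 | benzyl 6-[2-(tert-butyldiphenylsilyloxy)tridecyl]-2,4-dihydroxybenzoate | CCCCCCCCCCCC(O[Si](c1ccccc1)(c1ccccc1)C(C)(C)C)Cc1cc(O)cc(O)c1C(=O)OCc1ccccc1
F3 | step 8 | 6-[2-(tert-butyldiphenylsilyloxy)tridecyl]-2-hydroxy-4-methoxybenzoic acid | CCCCCCCCCCCC(O[Si](c1ccccc1)(c1ccccc1)C(C)(C)C)Cc1cc(OC)cc(O)c1C(=O)O
F4 | step 8 | 2-hydroxy-6-(2-hydroxytridecyl)-4-methoxybenzoic acid | CCCCCCCCCCCC(O)Cc1cc(OC)cc(O)c1C(=O)O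
F5 | step 5 | methyl (2E)-5-(tert-butyldiphenylsilyloxy)hexadec-2-enoate | CCCCCCCCCCCC(O[Si](c1ccccc1)(c1ccccc1)C(C)(C)C)C/C=C/C(=O)OC
F6 | step 5 | 1-benzyl 5-methyl 2-acetyl-3-[2-(tert-butyldiphenylsilyloxy)tridecyl]pentanedioate | CCCCCCCCCCCC(O[Si](c1ccccc1)(c1ccccc1)C(C)(C)C)CC(CC(=O)OC)C(C(C)=O)C(=O)OCc1ccccc1
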